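**Retrosynthetic overview**
1. Target ⇐ C1 ketone (methylenation last). The diequatorial 8‑chloro/9‑bromo pair ⇐ ring B 8,9‑epoxide, by bromide opening and a bromonium‑relayed 1,2‑halogen interchange.
2. Epoxide ⇐ trisubstituted ring B alkene ⇐ spiro enone (conjugate reduction/enol triflate, then Negishi methylation).
3. Ring B ⇐ intramolecular aldol condensation of a methyl ketone onto the aldehyde at the spiro carbon.
4. Ring A, its C–Br centre and the quaternary spiro carbon ⇐ acyclic enolised β‑keto aldehyde, by enantioselective bromo‑cycloetherification (C–O bond at the later CMe2 carbon) and a 1,3 O→C shift.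
5. Acyclic chain ⇐ 6‑methylhept‑5‑en‑2‑one + ethyl formate + methyl vinyl ketone. Ring order: transient oxane, ring A, ring B.

The cinchona 1,4‑phthalazinediyl diether, (DHQ)2PHAL or (DHQD)2PHAL, that leads to the (S)‑bromide in step 2 is identified by a test reaction.

Locants are those of spiro[5.5]undecane: C1 ketone/methylidene, C4 CHBr, C5 CMe2, C6 spiro, C8 and C9 the halogenated ring B carbons.

**Step 1**
Reactants: 1 6‑methylhept‑5‑en‑2‑one; 2 ethyl formate; 3 but‑3‑en‑2‑one
Product: 5 (5Z)-5-(hydroxymethylidene)-10-methylundec-9-ene-2,6-dione, via sodium enolate 4 (not isolated)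
Conditions: NaH (1.0 equiv), THF, 0 °C → rt; then 3, 0 °C; aq. HCl work‑up
Reagents that add atoms: none
Why: Claisen formylation at the methyl group gives the stabilised sodium enolate of the β‑keto aldehyde, whose central carbon then adds to the enone (Michael addition); the product is still enolisable, so it resists deformylation, and no stereocentre is formed.

**Step 2**
Reactants: 5 (5Z)-5-(hydroxymethylidene)-10-methylundec-9-ene-2,6-dione
Product: 7 (1R,3S)-3-bromo-2,2-dimethyl-6-oxo-1-(3-oxobutyl)cyclohexane-1-carbaldehyde, via oxanylidene aldehyde 6 (not isolated)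
Conditions: (DHQ)2PHAL or (DHQD)2PHAL (10 mol %, pseudoenantiomer chosen for the (S)‑bromide), NBS, CHCl3/hexane, −40 °C; then (CF3)2CHOH, Sc(OTf)3 (5 mol %), 0 °C
Reagents that add atoms: N‑bromosuccinimide, O=C1CCC(=O)N1Br
Why: Proposed new method: the enolised β‑keto aldehyde is a vinylogous carboxylic acid, so the quinuclidine of the cinchona catalyst ion‑pairs with it and passes Br+ from NBS to one face of the trisubstituted alkene while the ketone‑type enolate oxygen closes the six‑membered ring at the tertiary carbon (anti, Markovnikov), forming the C–O bond and fixing the C–Br centre (S); Sc(OTf)3 in (CF3)2CHOH then ionises that tertiary C–O bond with help from the antiperiplanar bromine (bromonium ion, configuration kept) and the Sc‑chelated dicarbonyl enolate recloses through carbon in a chair (Br equatorial, chelate‑held formyl equatorial, oxobutyl axial) to set the quaternary carbon (R); the closest known reaction types are cinchona‑catalysed asymmetric bromolactonisation, the Lewis‑acid 1,3 O‑to‑C shift of enol ethers and enantiospecific capture of bromonium ions released from β‑bromo esters.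

**Step 3**
Reactants: 7 (1R,3S)-3-bromo-2,2-dimethyl-6-oxo-1-(3-oxobutyl)cyclohexane-1-carbaldehyde
Product: 8 (4S,6S)-4-bromo-5,5-dimethylspiro[5.5]undec-7-ene-1,9-dione
Conditions: p‑TsOH·H2O (10 mol %), toluene, 80 °C (−H2O)
Reagents that add atoms: none
Why: Acid‑catalysed intramolecular aldol condensation (closing half of a Robinson‑type spiroannulation): the methyl‑ketone enol attacks the non‑enolisable aldehyde, the most electrophilic carbonyl, in a six‑membered closure and dehydrates to the enone; no stereocentre changes.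

**Step 4**
Reactants: 8 (4S,6S)-4-bromo-5,5-dimethylspiro[5.5]undec-7-ene-1,9-dione
Product: 10 (4S,6S)-4-bromo-5,5-dimethyl-1-oxospiro[5.5]undec-8-en-9-yl trifluoromethanesulfonate, via lithium enolate 9 (not isolated)
Conditions: LiBH(s‑Bu)3, THF, −78 °C; then PhNTf2, −78 → 0 °C
Reagents that add atoms: N‑phenylbis(trifluoromethanesulfonimide), O=S(=O)(N(c1ccccc1)S(=O)(=O)C(F)(F)F)C(F)(F)F
Why: Reductive triflation: the hindered borohydride adds 1,4 to the β‑unsubstituted enone faster than it attacks the hindered C1 ketone, and the regiodefined lithium enolate (C8=C9) is O‑sulfonylated, which fixes where the later alkene lies and hence which ring B methylene is C7.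

**Step 5**
Reactants: 10 (4S,6S)-4-bromo-5,5-dimethyl-1-oxospiro[5.5]undec-8-en-9-yl trifluoromethanesulfonate
Product: 11 (4S,6S)-4-bromo-5,5,9-trimethylspiro[5.5]undec-8-en-1-one
Conditions: MeZnCl, Pd(PPh3)4 (5 mol %), THF, 50 °C
Reagents that add atoms: methylzinc chloride, C[Zn]Cl
Why: Negishi coupling: zerovalent palladium inserts into the alkenyl C–OTf bond and not into the neopentyl secondary C–Br bond, and MeZnCl, inert to the ketone, transfers methyl; no stereocentre is formed.

**Step 6**
Reactants: 11 (4S,6S)-4-bromo-5,5,9-trimethylspiro[5.5]undec-8-en-1-one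
Product: 12 (4S,6S,8R,9S)-4-bromo-8,9-epoxy-5,5,9-trimethylspiro[5.5]undecan-1-one
Conditions: mCPBA, Na2HPO4, CH2Cl2, 0 °C
Reagents that add atoms: 3‑chloroperbenzoic acid, OOC(=O)c1cccc(Cl)c1
Why: Prilezhaev epoxidation under substrate control: in the ring B half‑chair the bulky CMe2 carbon is pseudo‑equatorial and the C1 carbonyl carbon pseudo‑axial over one alkene face, so the peracid adds anti to C1 and gives the (8R,9S)-epoxide; the hindered ketone is not oxidised at 0 °C.

**Step 7**
Reactants: 12 (4S,6S,8R,9S)-4-bromo-8,9-epoxy-5,5,9-trimethylspiro[5.5]undecan-1-one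
Product: 15 (4S,6S,8R,9R)-4,9-dibromo-8-chloro-5,5,9-trimethylspiro[5.5]undecan-1-one, via bromo silyl ether 13 (not isolated), via diaxial bromochloride 14 (not isolated)
Conditions: Me3SiBr, Bu4NBr (10 mol %), CH2Cl2, −40 °C; then TiCl4, −78 → −20 °C
Reagents that add atoms: bromotrimethylsilane, C[Si](C)(C)Br; titanium tetrachloride, Cl[Ti](Cl)(Cl)Cl
Why: Proposed new method: Me3SiBr opens the epoxide by trans‑diaxial attack of bromide at the secondary carbon C8 (Fürst–Plattner, inversion); TiCl4 then ionises the tertiary C9–O bond with anchimeric help from the antiperiplanar bromine and chloride first returns at C9 (diaxial 8‑bromo‑9‑chloro isomer), but this isomer re‑ionises until chloride attacks C8 instead, which moves bromine across the same face to C9 and chlorine to C8 (both centres inverted, net 1,2‑interchange) and relieves the syn‑axial C8–Br/C1 strain, the diequatorial product having no antiperiplanar neighbouring group and so being the sink; the closest known reaction types are silyl‑halide opening of epoxides, neighbouring‑group‑assisted substitution of trans‑halohydrins and the dyotropic diaxial‑to‑diequatorial rearrangement of vicinal dihalides.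

**Step 8**
Reactants: 15 (4S,6S,8R,9R)-4,9-dibromo-8-chloro-5,5,9-trimethylspiro[5.5]undecan-1-one
Product: 16 (4S,6R,8R,9R)-4,9-dibromo-8-chloro-5,5,9-trimethyl-1-methylidenespiro[5.5]undecane
Conditions: Cp2TiMe2, toluene, 65 °C, dark
Reagents that add atoms: dimethyltitanocene, C[Ti](C)(C1C=CC=C1)C1C=CC=C1
Why: Petasis methylenation: thermally formed Cp2Ti=CH2 olefinates the hindered ketone by [2+2] addition and cycloreversion under neutral conditions, so the γ‑bromo ketone is not enolised and the halides see no base; no stereocentre is touched (the C6 descriptor changes from S to R only because the CIP priorities change).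

**Compound list**
1 | 6‑methylhept‑5‑en‑2‑one | CC(=O)CCC=C(C)C | starting material
2 | ethyl formate | CCOC=O | starting material
3 | but‑3‑en‑2‑one (methyl vinyl ketone) | CC(=O)C=C | starting material
4 | sodium (1Z)-7-methyl-3-oxoocta-1,6-dien-1-olate | CC(C)=CCCC(=O)/C=C\[O-].[Na+] | intermediate
5 | (5Z)-5-(hydroxymethylidene)-10-methylundec-9-ene-2,6-dione | CC(=O)CC/C(=C/O)C(=O)CCC=C(C)C | intermediate
6 | (2Z)-2-[(5S)-5-bromo-6,6-dimethyloxan-2-ylidene]-5-oxohexanal | CC(=O)CC/C(C=O)=C1\CC[C@H](Br)C(C)(C)O1 | intermediate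
7 | (1R,3S)-3-bromo-2,2-dimethyl-6-oxo-1-(3-oxobutyl)cyclohexane-1-carbaldehyde | O=C1CC[C@H](Br)C(C)(C)[C@@]1(C=O)CCC(C)=O | intermediate
8 | (4S,6S)-4-bromo-5,5-dimethylspiro[5.5]undec-7-ene-1,9-dione | O=C1CC[C@H](Br)C(C)(C)[C@@]12CCC(=O)C=C2 | intermediate
9 | lithium (4S,6S)-4-bromo-5,5-dimethyl-1-oxospiro[5.5]undec-8-en-9-olate | O=C1CC[C@H](Br)C(C)(C)[C@@]12CCC([O-])=CC2.[Li+] | intermediate
10 | (4S,6S)-4-bromo-5,5-dimethyl-1-oxospiro[5.5]undec-8-en-9-yl trifluoromethanesulfonate | O=C1CC[C@H](Br)C(C)(C)[C@@]12CCC(OS(=O)(=O)C(F)(F)F)=CC2 | intermediate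
11 | (4S,6S)-4-bromo-5,5,9-trimethylspiro[5.5]undec-8-en-1-one | O=C1CC[C@H](Br)C(C)(C)[C@@]12CCC(C)=CC2 | intermediate
12 | (4S,6S,8R,9S)-4-bromo-8,9-epoxy-5,5,9-trimethylspiro[5.5]undecan-1-one | O=C1CC[C@H](Br)C(C)(C)[C@@]12CC[C@]3(C)O[C@@H]3C2 | intermediate
13 | (4S,6S,8S,9S)-4,8-dibromo-5,5,9-trimethyl-9-[(trimethylsilyl)oxy]spiro[5.5]undecan-1-one | O=C1CC[C@H](Br)C(C)(C)[C@@]12CC[C@](C)(O[Si](C)(C)C)[C@@H](Br)C2 | intermediate
14 | (4S,6S,8S,9S)-4,8-dibromo-9-chloro-5,5,9-trimethylspiro[5.5]undecan-1-one | O=C1CC[C@H](Br)C(C)(C)[C@@]12CC[C@](C)(Cl)[C@@H](Br)C2 | intermediate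
15 | (4S,6S,8R,9R)-4,9-dibromo-8-chloro-5,5,9-trimethylspiro[5.5]undecan-1-one | O=C1CC[C@H](Br)C(C)(C)[C@@]12CC[C@@](C)(Br)[C@H](Cl)C2 | intermediate
16 | (4S,6R,8R,9R)-4,9-dibromo-8-chloro-5,5,9-trimethyl-1-methylidenespiro[5.5]undecane | C=C1CC[C@H](Br)C(C)(C)[C@@]12CC[C@@](C)(Br)[C@H](Cl)C2 | target

**Total steps:** 8. **Longest linear sequence:** 8 (1 → 16).

**Steps most likely to fail**

Step 2 (new method). Risks: NBS may brominate the enol carbon instead of the alkene, bromonium transfer may erode the ee, and the vicinal quaternary bond may lose out to elimination. Fallback with known chemistry, setting out from 1 (with 2) and coming back at 7: formylate 1 with 2 (NaH) and isolate (1Z)-1-hydroxy-7-methylocta-1,6-dien-3-one F1. Cyclise it with the achiral bromonium source Et2SBr·SbCl5Br (MeNO2, −25 °C; bromonium‑induced cation–olefin cyclisation with an enol terminator) to racemic 4-bromo-2-[(Z)-hydroxymethylidene]-3,3-dimethylcyclohexan-1-one F2. Condense with (1S)-1-phenylethan-1-amine, separate the diastereomeric enaminones by crystallisation and keep (4S)-4-bromo-3,3-dimethyl-2-[(Z)-{[(1S)-1-phenylethyl]amino}methylidene]cyclohexan-1-one F3. Hydrolyse (aq. HCl, THF) to (4S)-4-bromo-2-[(Z)-hydroxymethylidene]-3,3-dimethylcyclohexan-1-one F4. Michael addition of F4 to 3 (Et3N, CH2Cl2), the enone entering anti to the C–Br bond, gives 7.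

Step 7 (new method). Risks: the relay may stop at 14, bromide may open the epoxide at the tertiary carbon, or elimination may intervene. Fallback with known chemistry, setting out from 12 and coming back at 15: open 12 with Li2NiBr4 (THF, 0 °C) to the trans‑diaxial bromohydrin (4S,6S,8S,9S)-4,8-dibromo-9-hydroxy-5,5,9-trimethylspiro[5.5]undecan-1-one F5. Replace the tertiary hydroxyl by chloride with retention through the neighbouring bromine (SOCl2, CH2Cl2, −20 °C) and isolate 14. Then let the diaxial vicinal dihalide undergo the known thermal 1,2‑interchange (dyotropic rearrangement; toluene, 60–80 °C) to 15.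

Step 8. Risks: the ketone is very hindered and the tertiary bromide may not survive 65 °C with the titanium reagent. Fallback setting out from 11 and coming back at 16: methylenate before the halogens are in place (Zn, CH2Br2, TiCl4, THF) to (4S,6R)-4-bromo-5,5,9-trimethyl-1-methylidenespiro[5.5]undec-8-ene F6. Epoxidise the more electron‑rich trisubstituted ring B alkene chemoselectively (mCPBA, 1.0 equiv, −20 °C) to (4S,6R,8R,9S)-4-bromo-8,9-epoxy-5,5,9-trimethyl-1-methylidenespiro[5.5]undecane F7. Submit F7 to the step 7 halogenation (or its stepwise version) to reach 16 directly.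

**Further compounds**
F1 | step 2 | (1Z)-1-hydroxy-7-methylocta-1,6-dien-3-one | CC(C)=CCCC(=O)/C=C\O
F2 | step 2 | racemic 4-bromo-2-[(Z)-hydroxymethylidene]-3,3-dimethylcyclohexan-1-one | O=C1CCC(Br)C(C)(C)/C1=C/O
F3 | step 2 | (4S)-4-bromo-3,3-dimethyl-2-[(Z)-{[(1S)-1-phenylethyl]amino}methylidene]cyclohexan-1-one | O=C1CC[C@H](Br)C(C)(C)/C1=C/N[C@@H](C)c1ccccc1
F4 | step 2 | (4S)-4-bromo-2-[(Z)-hydroxymethylidene]-3,3-dimethylcyclohexan-1-one | O=C1CC[C@H](Br)C(C)(C)/C1=C/O
F5 | step 7 | (4S,6S,8S,9S)-4,8-dibromo-9-hydroxy-5,5,9-trimethylspiro[5.5]undecan-1-one | O=C1CC[C@H](Br)C(C)(C)[C@@]12CC[C@](C)(O)[C@@H](Br)C2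
F6 | step 8 | (4S,6R)-4-bromo-5,5,9-trimethyl-1-methylidenespiro[5.5]undec-8-ene | C=C1CC[C@H](Br)C(C)(C)[C@@]12CCC(C)=CC2
F7 | step 8 | (4S,6R,8R,9S)-4-bromo-8,9-epoxy-5,5,9-trimethyl-1-methylidenespiro[5.5]undecane | C=C1CC[C@H](Br)C(C)(C)[C@@]12CC[C@]3(C)O[C@@H]3C2
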